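The retrosynthesis first removes two benzyl ethers, then opens the pyranone at O1–C2. Chromone C2 is a lone CH between O1 and the aryl-bearing C3, so it is read as the oxidised α-methyl group of a 2-aryl-1-(2-hydroxyaryl)propan-1-one.
The next cut is the Cα–aryl bond (future chromone C3 to chromene C5), made by Pd enolate arylation of a protected 2',4'-dihydroxypropiophenone with a 5-bromo-2H-chromene.
The dimethylpyran ring is cut at O1–C2 and C4–C4a, which leads to a 1,1-dimethylpropargyl ether and aromatic Claisen cyclisation on a phenol obtained from 5-bromo-o-vanillin by Baeyer–Villiger oxidation.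
In the forward direction the dimethylpyran ring is built first on the bromoarene, the two fragments are then joined, and the pyranone ring closes last by aerobic Pd(II) dehydrogenation, oxa-Michael addition and a second dehydrogenation.
The target has no stereocentre. The only sp3 stereocentre on the way (Cα of the propanone, then C3 of the isoflavanone) is racemic and ends as sp2 C3.
Key step: step 9

Remark: the target SMILES carries no stereodescriptor and the molecule is achiral, so the "single enantiomer" is simply the one constitution drawn and no asymmetric step is needed.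

Step 1
Reactants: 1 5-bromo-2-hydroxy-3-methoxybenzaldehyde (5-bromo-o-vanillin)
Product: 2 2-(benzyloxy)-5-bromo-3-methoxybenzaldehyde
Conditions: BnBr, K2CO3, DMF, 60 °C
Reagents that add atoms: benzyl bromide, BrCc1ccccc1
Why: Williamson etherification, in which the acidic aldehyde-conjugated phenoxide is alkylated cleanly by benzyl bromide while the aryl bromide and the aldehyde are inert to K2CO3.

Step 2
Reactants: 2 2-(benzyloxy)-5-bromo-3-methoxybenzaldehyde
Product: 4 2-(benzyloxy)-5-bromo-3-methoxyphenol, via 2-(benzyloxy)-5-bromo-3-methoxyphenyl formate 3 (not isolated)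
Conditions: mCPBA, CH2Cl2, 40 °C; NaHCO3 wash; then K2CO3 (cat.), MeOH, rt
Reagents that add atoms: mCPBA (3-chloroperoxybenzoic acid), OOC(=O)c1cccc(Cl)c1
Why: Baeyer–Villiger (Dakin-type) oxidation, in which the electron-rich aryl group of an o-alkoxybenzaldehyde migrates in preference to hydride to give formate 3, and mild methanolysis then frees the phenol without touching the benzyl ether or the bromide.

Step 3
Reactants: 4 2-(benzyloxy)-5-bromo-3-methoxyphenol; 5 3-chloro-3-methylbut-1-yne
Product: 6 2-(benzyloxy)-5-bromo-1-methoxy-3-[(2-methylbut-3-yn-2-yl)oxy]benzene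
Conditions: K2CO3, KI (cat.), CuI (cat.), acetone, reflux
Reagents that add atoms: none
Why: Copper-assisted O-alkylation of a phenoxide with a tertiary propargylic chloride, the standard entry to aryl 1,1-dimethylpropargyl ethers.

Step 4
Reactants: 6 2-(benzyloxy)-5-bromo-1-methoxy-3-[(2-methylbut-3-yn-2-yl)oxy]benzene
Product: 8 8-(benzyloxy)-5-bromo-7-methoxy-2,2-dimethyl-2H-chromene, via 2-(benzyloxy)-5-bromo-3-methoxy-6-(3-methylbuta-1,2-dien-1-yl)phenol 7 (not isolated)
Conditions: PhNEt2, 190 °C
Reagents that add atoms: none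
Why: Aromatic propargyl Claisen rearrangement to the only free ortho carbon (next to bromine, the other ortho carbon carrying OBn) gives allenylphenol 7, which closes by 1,5-hydrogen shift and oxa-6π electrocyclisation, the standard thermal 2,2-dimethylchromene synthesis, and this fixes the 5-bromo-7-methoxy-8-benzyloxy pattern.

Step 5
Reactants: 9 1-(2,4-dihydroxyphenyl)propan-1-one (2',4'-dihydroxypropiophenone)
Product: 10 1-[4-(benzyloxy)-2-hydroxyphenyl]propan-1-one
Conditions: BnBr (1.05 equiv), K2CO3, acetone, reflux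
Reagents that add atoms: benzyl bromide, BrCc1ccccc1
Why: Regioselective Williamson etherification, since the 2'-OH is held in a hydrogen bond to the ketone and is far less nucleophilic, so one equivalent of benzyl bromide alkylates only the 4'-OH.

Step 6
Reactants: 10 1-[4-(benzyloxy)-2-hydroxyphenyl]propan-1-one
Product: 11 1-[4-(benzyloxy)-2-(methoxymethoxy)phenyl]propan-1-one
Conditions: NaH (1.1 equiv), MOMCl, DMF, 0 °C to rt
Reagents that add atoms: chloromethyl methyl ether (MOMCl), COCCl
Why: MOM acetal protection through the sodium phenoxide, which breaks the chelate, masks a phenol that would otherwise consume base and bind palladium in the enolate arylation, and can later be removed without affecting the benzyl ethers.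

Step 7
Reactants: 8 8-(benzyloxy)-5-bromo-7-methoxy-2,2-dimethyl-2H-chromene; 11 1-[4-(benzyloxy)-2-(methoxymethoxy)phenyl]propan-1-one
Product: 12 racemic 1-[4-(benzyloxy)-2-(methoxymethoxy)phenyl]-2-[8-(benzyloxy)-7-methoxy-2,2-dimethyl-2H-chromen-5-yl]propan-1-one
Conditions: Pd2(dba)3 (2 mol %), P(t-Bu)3·HBF4 (5 mol %), NaOt-Bu (2.2 equiv), THF, 70 °C
Reagents that add atoms: none
Why: Buchwald–Hartwig–Miura palladium-catalysed α-arylation of a ketone enolate, which is established for propiophenone enolates with ortho-substituted and 1-naphthyl-type aryl bromides under bulky electron-rich phosphine ligation; only one enolisable site exists, a second arylation at the now tertiary carbon is sterically blocked, and the new α-stereocentre forms racemic, which does not matter because it becomes sp2 in step 9.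

Step 8
Reactants: 12 racemic 1-[4-(benzyloxy)-2-(methoxymethoxy)phenyl]-2-[8-(benzyloxy)-7-methoxy-2,2-dimethyl-2H-chromen-5-yl]propan-1-one
Product: 13 racemic 1-[4-(benzyloxy)-2-hydroxyphenyl]-2-[8-(benzyloxy)-7-methoxy-2,2-dimethyl-2H-chromen-5-yl]propan-1-one
Conditions: p-TsOH·H2O (20 mol %), MeOH–THF, 40 °C
Reagents that add atoms: none
Why: Acid-catalysed acetal methanolysis, in which the MOM ether ortho to the ketone is the only acetal and is especially labile because the freed phenol hydrogen-bonds to the carbonyl, so catalytic sulfonic acid suffices and the aryl benzyl ethers, the methyl ether and the chromene alkene are left alone.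

Step 9
Reactants: 13 racemic 1-[4-(benzyloxy)-2-hydroxyphenyl]-2-[8-(benzyloxy)-7-methoxy-2,2-dimethyl-2H-chromen-5-yl]propan-1-one
Product: 16 7-(benzyloxy)-3-[8-(benzyloxy)-7-methoxy-2,2-dimethyl-2H-chromen-5-yl]-4H-chromen-4-one, via 1-[4-(benzyloxy)-2-hydroxyphenyl]-2-[8-(benzyloxy)-7-methoxy-2,2-dimethyl-2H-chromen-5-yl]prop-2-en-1-one 14 (not isolated), via racemic 7-(benzyloxy)-3-[8-(benzyloxy)-7-methoxy-2,2-dimethyl-2H-chromen-5-yl]-2,3-dihydro-4H-chromen-4-one 15 (not isolated)
Conditions: Pd(TFA)2 (10 mol %), 5-nitro-1,10-phenanthroline (20 mol %), O2 (1 atm), DMSO, 100 °C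
Reagents that add atoms: none
Why: Proposed new method: the 2'-phenoxide/ketone chelate of 13 holds Pd(II) next to the doubly activated (benzylic and α-keto) C–H, which is cleaved to a tertiary palladium enolate whose only β-hydrogens sit on the methyl group, so that β-hydride elimination can lead only to the 2-aryl enone 14. The 2'-OH then adds to the CH2 terminus of 14 in a 6-endo-trig oxa-Michael closure that forms O1–C2 and the pyranone ring, the way 2-aryl-1-(2-hydroxyaryl)prop-2-en-1-ones are known to collapse to isoflavanones, and gives 15. C3–H of 15 is again benzylic and α to the ketone, so a second enolate palladation and syn β-hydride elimination of a C2 hydrogen gives chromone 16, which drains the reversible oxa-Michael equilibrium, while O2 reoxidises Pd(0). The closest known reaction types are the Pd(II)/O2 oxidative cyclisation of 2'-hydroxydihydrochalcones to flavones and the aerobic Pd(II) α,β-dehydrogenation of ketones and chromanones; dehydrogenation into the α-methyl group of an α-arylpropiophenone has not been shown. No stereocentre is created in the product, since the racemic α-carbon of 13 and C3 of 15 both end as the sp2 carbon C3 of 16. The step needs dehydrogenation of the ketone in preference to oxidation of the chromene C3=C4 alkene and of the benzylic ether CH2 groups, which is secured by the chelating o-hydroxyaryl ketone that directs palladium to the enolate, by the quaternary C2 that leaves the chromene without allylic hydrogens, and by the gem-dimethyl shielding of that cis-disubstituted alkene against Wacker-type attack.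

Step 10
Reactants: 16 7-(benzyloxy)-3-[8-(benzyloxy)-7-methoxy-2,2-dimethyl-2H-chromen-5-yl]-4H-chromen-4-one
Product: 17 7-hydroxy-3-(8-hydroxy-7-methoxy-2,2-dimethyl-2H-chromen-5-yl)-4H-chromen-4-one (target)
Conditions: BCl3 (5 equiv), pentamethylbenzene (6 equiv), CH2Cl2, −78 °C; then H2O
Reagents that add atoms: none
Why: Lewis-acid debenzylation with a non-basic cation scavenger, in which BCl3 activates the aryl benzyl ether oxygens and pentamethylbenzene traps the benzyl cation by Friedel–Crafts alkylation, so that at −78 °C the aryl methyl ether, the chromone and the chromene alkene (which hydrogenolysis would saturate) should remain intact.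

Compound list
1 | 5-bromo-2-hydroxy-3-methoxybenzaldehyde (5-bromo-o-vanillin) | COc1cc(Br)cc(C=O)c1O | starting material
2 | 2-(benzyloxy)-5-bromo-3-methoxybenzaldehyde | COc1cc(Br)cc(C=O)c1OCc1ccccc1 | intermediate
3 | 2-(benzyloxy)-5-bromo-3-methoxyphenyl formate | COc1cc(Br)cc(OC=O)c1OCc1ccccc1 | intermediate
4 | 2-(benzyloxy)-5-bromo-3-methoxyphenol | COc1cc(Br)cc(O)c1OCc1ccccc1 | intermediate
5 | 3-chloro-3-methylbut-1-yne | CC(C)(Cl)C#C | starting material
6 | 2-(benzyloxy)-5-bromo-1-methoxy-3-[(2-methylbut-3-yn-2-yl)oxy]benzene | COc1cc(Br)cc(OC(C)(C)C#C)c1OCc1ccccc1 | intermediate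
7 | 2-(benzyloxy)-5-bromo-3-methoxy-6-(3-methylbuta-1,2-dien-1-yl)phenol | COc1cc(Br)c(C=C=C(C)C)c(O)c1OCc1ccccc1 | intermediate
8 | 8-(benzyloxy)-5-bromo-7-methoxy-2,2-dimethyl-2H-chromene | COc1cc(Br)c2C=CC(C)(C)Oc2c1OCc1ccccc1 | intermediate
9 | 1-(2,4-dihydroxyphenyl)propan-1-one (2',4'-dihydroxypropiophenone) | CCC(=O)c1ccc(O)cc1O | starting material
10 | 1-[4-(benzyloxy)-2-hydroxyphenyl]propan-1-one | CCC(=O)c1ccc(OCc2ccccc2)cc1O | intermediate
11 | 1-[4-(benzyloxy)-2-(methoxymethoxy)phenyl]propan-1-one | CCC(=O)c1ccc(OCc2ccccc2)cc1OCOC | intermediate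
12 | racemic 1-[4-(benzyloxy)-2-(methoxymethoxy)phenyl]-2-[8-(benzyloxy)-7-methoxy-2,2-dimethyl-2H-chromen-5-yl]propan-1-one | COc1cc(C(C)C(=O)c2ccc(OCc3ccccc3)cc2OCOC)c2C=CC(C)(C)Oc2c1OCc1ccccc1 | intermediate
13 | racemic 1-[4-(benzyloxy)-2-hydroxyphenyl]-2-[8-(benzyloxy)-7-methoxy-2,2-dimethyl-2H-chromen-5-yl]propan-1-one | COc1cc(C(C)C(=O)c2ccc(OCc3ccccc3)cc2O)c2C=CC(C)(C)Oc2c1OCc1ccccc1 | intermediate
14 | 1-[4-(benzyloxy)-2-hydroxyphenyl]-2-[8-(benzyloxy)-7-methoxy-2,2-dimethyl-2H-chromen-5-yl]prop-2-en-1-one | COc1cc(C(=C)C(=O)c2ccc(OCc3ccccc3)cc2O)c2C=CC(C)(C)Oc2c1OCc1ccccc1 | intermediate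
15 | racemic 7-(benzyloxy)-3-[8-(benzyloxy)-7-methoxy-2,2-dimethyl-2H-chromen-5-yl]-2,3-dihydro-4H-chromen-4-one | COc1cc(C2COc3cc(OCc4ccccc4)ccc3C2=O)c2C=CC(C)(C)Oc2c1OCc1ccccc1 | intermediate
16 | 7-(benzyloxy)-3-[8-(benzyloxy)-7-methoxy-2,2-dimethyl-2H-chromen-5-yl]-4H-chromen-4-one | COc1cc(-c2coc3cc(OCc4ccccc4)ccc3c2=O)c2C=CC(C)(C)Oc2c1OCc1ccccc1 | intermediate
17 | 7-hydroxy-3-(8-hydroxy-7-methoxy-2,2-dimethyl-2H-chromen-5-yl)-4H-chromen-4-one | COc1cc(-c2coc3cc(O)ccc3c2=O)c2c(c1O)OC(C)(C)C=C2 | target

Total step count: 10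
Longest linear sequence: 8 steps (steps 1, 2, 3, 4, 7, 8, 9, 10)

Steps most likely to fail

1. Step 9 (new method).
- **Risk:** Palladation of the crowded tertiary α-carbon may be too slow. Autoxidative C–C cleavage at that benzylic position, Wacker-type attack on the chromene alkene, or catalyst decomposition to palladium black could then take over.
- **Fallback:** This uses known chemistry and takes C2 from a C1 reagent instead of from the α-methyl group. It sets out from bromide 8 and returns to the route at 16. Commercial 1-[4-(benzyloxy)-2-hydroxyphenyl]ethan-1-one F1 is converted with NaH and MOMCl into 1-[4-(benzyloxy)-2-(methoxymethoxy)phenyl]ethan-1-one F2. This is α-arylated with 8 under the conditions of step 7 to the deoxybenzoin 1-[4-(benzyloxy)-2-(methoxymethoxy)phenyl]-2-[8-(benzyloxy)-7-methoxy-2,2-dimethyl-2H-chromen-5-yl]ethan-1-one F3. Catalytic p-TsOH in MeOH frees the phenol to give 1-[4-(benzyloxy)-2-hydroxyphenyl]-2-[8-(benzyloxy)-7-methoxy-2,2-dimethyl-2H-chromen-5-yl]ethan-1-one F4. Heating F4 with N,N-dimethylformamide dimethyl acetal in toluene (enaminone formation and cyclisation, the classical deoxybenzoin isoflavone synthesis) gives 16.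

2. Step 7.
- **Risk:** Oxidative addition of the electron-rich, peri-hindered bromide or reductive elimination from the crowded aryl palladium enolate may be slow. Protodebromination or Heck-type engagement of the chromene alkene could then compete.
- **Fallback:** This reverses the polarity of the two partners. It sets out from 8 and 11 and returns at 12. The lithium enolate of 11 (LiHMDS, THF, −78 °C) is brominated with NBS to racemic 2-bromo-1-[4-(benzyloxy)-2-(methoxymethoxy)phenyl]propan-1-one F5. Bromide 8 is converted by bromine–lithium exchange (n-BuLi, −78 °C) and ZnCl2 into chloro[8-(benzyloxy)-7-methoxy-2,2-dimethyl-2H-chromen-5-yl]zinc F6. The two are joined by nickel-catalysed Negishi arylation of the secondary α-bromo ketone (NiCl2·glyme, tridentate nitrogen ligand, glyme–THF, −30 °C) to give 12.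

3. Step 10.
- **Risk:** The chromene alkene is electron-rich, with OMe para and O1 ortho to C4a. It may be protonated or chlorinated by the BCl3/HCl medium, leading to oligomerisation. The methyl ether next to the freed 8-O–boron group may also be lost through chelation.
- **Fallback:** This sacrifices the alkene and restores it afterwards. It sets out from 16 and returns at 17. Hydrogenolysis (H2, Pd/C, EtOAc–MeOH) removes both benzyl groups and saturates C3=C4 to give 7-hydroxy-3-(8-hydroxy-7-methoxy-2,2-dimethyl-3,4-dihydro-2H-chromen-5-yl)-4H-chromen-4-one F7. Ac2O and pyridine give 3-[8-(acetyloxy)-7-methoxy-2,2-dimethyl-3,4-dihydro-2H-chromen-5-yl]-4-oxo-4H-chromen-7-yl acetate F8. DDQ in refluxing dioxane (the known dehydrogenation of 2,2-dimethylchromans) gives 3-[8-(acetyloxy)-7-methoxy-2,2-dimethyl-2H-chromen-5-yl]-4-oxo-4H-chromen-7-yl acetate F9. Methanolysis with catalytic K2CO3 gives 17.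

Further compounds
F1 | step 9 | 1-[4-(benzyloxy)-2-hydroxyphenyl]ethan-1-one (commercial) | CC(=O)c1ccc(OCc2ccccc2)cc1O
F2 | step 9 | 1-[4-(benzyloxy)-2-(methoxymethoxy)phenyl]ethan-1-one | CC(=O)c1ccc(OCc2ccccc2)cc1OCOC
F3 | step 9 | 1-[4-(benzyloxy)-2-(methoxymethoxy)phenyl]-2-[8-(benzyloxy)-7-methoxy-2,2-dimethyl-2H-chromen-5-yl]ethan-1-one | COc1cc(CC(=O)c2ccc(OCc3ccccc3)cc2OCOC)c2C=CC(C)(C)Oc2c1OCc1ccccc1
F4 | step 9 | 1-[4-(benzyloxy)-2-hydroxyphenyl]-2-[8-(benzyloxy)-7-methoxy-2,2-dimethyl-2H-chromen-5-yl]ethan-1-one | COc1cc(CC(=O)c2ccc(OCc3ccccc3)cc2O)c2C=CC(C)(C)Oc2c1OCc1ccccc1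
F5 | step 7 | racemic 2-bromo-1-[4-(benzyloxy)-2-(methoxymethoxy)phenyl]propan-1-one | CC(Br)C(=O)c1ccc(OCc2ccccc2)cc1OCOC
F6 | step 7 | chloro[8-(benzyloxy)-7-methoxy-2,2-dimethyl-2H-chromen-5-yl]zinc | COc1cc([Zn]Cl)c2C=CC(C)(C)Oc2c1OCc1ccccc1
F7 | step 10 | 7-hydroxy-3-(8-hydroxy-7-methoxy-2,2-dimethyl-3,4-dihydro-2H-chromen-5-yl)-4H-chromen-4-one | COc1cc(-c2coc3cc(O)ccc3c2=O)c2CCC(C)(C)Oc2c1O
F8 | step 10 | 3-[8-(acetyloxy)-7-methoxy-2,2-dimethyl-3,4-dihydro-2H-chromen-5-yl]-4-oxo-4H-chromen-7-yl acetate | COc1cc(-c2coc3cc(OC(C)=O)ccc3c2=O)c2CCC(C)(C)Oc2c1OC(C)=O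
F9 | step 10 | 3-[8-(acetyloxy)-7-methoxy-2,2-dimethyl-2H-chromen-5-yl]-4-oxo-4H-chromen-7-yl acetate | COc1cc(-c2coc3cc(OC(C)=O)ccc3c2=O)c2C=CC(C)(C)Oc2c1OC(C)=O
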